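## The problem

Target 17 is 1-[(2R,5R)-5-butyloxolan-2-yl]hexadecan-2-one. It is an oxolane whose C5 carries a butyl group and whose C2 carries a CH2–CO–C14H29 arm; C3 and C4 are plain methylenes. The only stereocentres are C2 and C5, both R, which places the two side chains cis across the ring oxygen. They are 1,4-related through O1, and no ring substituent exists through which one could steer the other once the ring is closed. The cis relationship therefore has to be set while the ring forms, and the absolute configuration has to come from one purchased stereocentre that is relayed to the second. The ketone lies β to the ring oxygen, so base or strong acid can enolise the arm, expel O1 from C2 (retro-oxa-Michael) and reclose, which would scramble C2. The ketone and the aldehyde before it must therefore be made late and handled near neutrality. The enabling feature is that O1–C5 with its butyl group is the carbonyl of pentanal, while C2–C3–C4 is a three-carbon unit with a stereogenic terminus. That is the pattern of a (3+2) annulation of an aldehyde with a donor–acceptor cyclopropane in which C2 is the donor carbon and C4 the acceptor carbon. C4 bears only hydrogen in the target, so the activating geminal diester has to be removed without trace afterwards.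

## Retrosynthesis

**17 ⇒ 16 ⇒ 13 + 15 (from 14).** The ketone is taken back to secondary alcohol 16, and the bond between the carbinol carbon and C3 of the chain is cut. This separates the whole tetradecyl tail, as Grignard reagent 15 made from bromide 14, from aldehyde 13. The neighbouring cut (C1–C2 of the chain) would need an acyl-anion equivalent to displace a leaving group on a primary carbon β to the ring oxygen, a slow substitution. The chosen cut removes fourteen of the twenty-four carbons in one operation. The forward steps must add 15 to a β-alkoxy aldehyde faster than they enolise it and must oxidise 16 without base. The carbinol configuration of 16 is irrelevant because it is erased in 17.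

**13 ⇒ 12 ⇒ 11.** No skeletal bond is cut; the aldehyde is traced to primary alcohol 12 and this to benzyl ether 11. Benzyl is preferred to a silyl ether or an ester because the group must pass a tin Lewis acid (step 3), hot aqueous hydroxide (step 4) and a photoredox oxidation (step 5), then leave under neutral hydrogenolysis. Carrying the arm at the aldehyde or acid level would place an enolisable, chelating group beside the donor carbon of the key step. The precursor is no smaller, but its only function outside the ring is an inert ether. The forward steps need a hydrogenolysis that spares the two ring C–O bonds and an oxidation that stops at the aldehyde.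

**11 ⇒ 9 ⇒ 8.** In the retrosynthetic sense two carboxyl groups are put back on C4 of the target (C3 in the locants of 8, 9 and 10). The diester is what makes the three-carbon unit reactive, and it sits where the target has only hydrogen. The classical sequence (dealkoxycarbonylation, hydrolysis, radical decarboxylation) needs three operations. Hydrolysis to malonic acid 9 followed by a double hydrodecarboxylation through monoacid 10 needs two. Precursor 8 is larger, but it is the direct product of the annulation. The removal must not disturb the adjacent butyl-bearing stereocentre: the quaternary diester cannot enolise, and the radical formed on decarboxylation sits on a carbon that ends as CH2.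

**8 ⇒ 6 + 7.** This is the key disconnection: O1–C2 and C4–C5 (target numbering) are cut together. Cutting both C–O bonds instead leads to symmetrical precursors whose arms must be differentiated and extended. Cutting C2–C3 leads to a radical cyclisation that needs an enantioselective step elsewhere. Only this cut divides the ring into pentanal 7, which already carries the butyl group, and cyclopropane 6, whose single stereocentre comes from the chiral pool. A ring with two stereocentres is reduced to one stereocentre in a three-membered ring plus an achiral five-carbon aldehyde. The forward reaction must open 6 with inversion at the donor carbon, close the ring cis-selectively, tolerate the benzyl ether and accept an enolisable aliphatic aldehyde.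

**6 ⇒ 3 + 4.** The two bonds from the malonate carbon to C2 and C3 of the cyclopropane are cut, giving dimethyl malonate 4 and cyclic sulfate 3 as a 1,2-bis-electrophile. An asymmetric carbene-transfer cyclopropanation would need a chiral catalyst to do what the sulfate does by plain SN2 inversion. The strained ring is reduced to a four-carbon diol derivative and a commodity diester. The second alkylation must be a clean 3-exo-tet displacement with inversion. The same enantiomer of 6 results whichever carbon of 3 is attacked first, because the stereogenic carbon is substituted exactly once and by SN2.

**3 ⇒ 1.** The two S–O bonds are cut, returning diol 1; no C–O bond at the stereocentre is touched. This activates both hydroxyls at once and differentiates them after the first opening. The forward sequence must form the sulfite and oxidise it without oxidising the benzyl ether.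

## Roads not taken

**Alternative 1:** (4+3) cycloaddition of furan A1 with the oxyallyl cation from 1,1,3,3-tetrabromopropan-2-one A2, then unzipping of the carbocycle.
- **Cut:** the bonds from C2 and C5 of the oxolane to their first side-chain carbons are traced to the two new bonds of a seven-membered ring laid across the furan.
- **Forward key step:** a zinc–copper couple generates the oxyallyl cation from A2, this adds across the 2,5-positions of A1, and zinc debromination in the same pot gives meso-8-oxabicyclo[3.2.1]oct-6-en-3-one A3.
- **Merits:** the cis relationship is guaranteed by the bridged topology, which is firmer than the transition-state preference the chosen plan relies on. The materials are very cheap.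
- **Weak points:** A3 is achiral, so absolute configuration needs a separate desymmetrisation (a stoichiometric chiral lithium amide or an enzymatic Baeyer–Villiger oxidation). Opening the three-carbon bridge leaves a two-carbon ester arm and a one-carbon hydroxymethyl arm. The butyl group must then be built by oxidation, Wittig olefination and hydrogenation, and the tail added through an amide. An honest count is eleven to twelve steps.
- **Comparison:** the chosen plan sets against the topological certainty of A3 that pentanal 7 delivers the butyl group intact, that absolute and relative configuration arise in one bond-forming step from a purchased stereocentre, and that it is shorter.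

**Alternative 2:** permanganate oxidative cyclisation of hexa-1,5-diene A4 and lipase desymmetrisation.
- **Cut:** both ring C–O bonds (O1–C2 and O1–C5).
- **Forward key step:** permanganate adds across one alkene of A4 and the resulting manganese ester adds across the second, giving meso-[(2R,5S)-oxolane-2,5-diyl]dimethanol A5 with both arms cis. A lipase then acetylates one arm to give [(2R,5S)-5-(hydroxymethyl)oxolan-2-yl]methyl acetate A6 or its enantiomer. Either serves, since the two arms are simply elaborated in the opposite order.
- **Merits:** the core is reached in one step from a six-carbon hydrocarbon, the cis selectivity is inherent in the mechanism, and the enantioselection is enzymatic and cheap. In these respects it is at least the equal of the chosen plan.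
- **Weak points:** over-oxidation limits the efficiency of the cyclisation for the simplest diene. Both arms of A5 are one-carbon hydroxymethyl groups. One needs three more carbons. The other needs an acyl group attached to a primary carbon β to the ring oxygen, a poor SN2 site, or else a one-carbon homologation. With protecting-group changes the count exceeds eleven steps.
- **Comparison:** the chosen plan is convergent where this one is not, since both side chains arrive with the right carbon count.

**Alternative 3:** β-alkoxyacrylate radical cyclisation closing C2–C3.
- **Cut:** the C2–C3 ring bond.
- **Forward key step:** the primary radical generated from ethyl (2E)-3-{[(3R)-1-iodoheptan-3-yl]oxy}prop-2-enoate A7 with a tin hydride and a radical initiator adds 5-exo-trig to the acrylate β-carbon. This gives ethyl 2-[(2R,5R)-5-butyloxolan-2-yl]acetate A8.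
- **Merits:** the cis-2,5 preference of this cyclisation is well grounded. A8 already has the arm at the right oxidation level, so amide formation and addition of Grignard reagent 15 finish the synthesis. The whole route from pentanal 7 is about seven steps, two fewer than the chosen plan, and it has no traceless group to delete. On step count this road is better.
- **Weak points:** the one stereocentre of A7 must be created by an enantioselective reaction (asymmetric allylation of 7 or asymmetric reduction of a β-keto ester). The sequence is linear, and the key step uses a stoichiometric organotin hydride with its purification burden.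
- **Comparison:** the chosen plan offers stereochemistry taken from a purchased diol by stereospecific SN2 events, and a convergent union of two simple fragments that forms both ring bonds and both stereocentres at once. It pays for this with a stoichiometric tin Lewis acid and the two steps that remove the diester.

Key step: step 3

Remark on the chemistry: diol 1 is assumed to be bought as the enantiopure S compound (a malic acid-derived catalogue building block), and its purity is assumed to carry through steps 1–3 because every event at that carbon is an SN2 displacement.

## Route

Step 1
Reactants: 1 (2S)-4-(benzyloxy)butane-1,2-diol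
Product: 3 (4S)-4-[2-(benzyloxy)ethyl]-1,3,2-dioxathiolane 2,2-dioxide, via cyclic sulfite 2 (not isolated)
Conditions: SOCl2, Et3N, CH2Cl2, 0 °C; aqueous wash, then RuCl3·xH2O (0.5 mol%), NaIO4, MeCN/H2O, 0 °C
Reagents that add atoms: thionyl chloride, O=S(Cl)Cl; sodium periodate, [Na+].[O-]I(=O)(=O)=O
Why: Cyclic sulfite formation followed by RuO4-catalysed oxidation to the cyclic sulfate; no C–O bond of the stereocentre is broken, so the S configuration is retained. The sulfite oxidation is complete within minutes at 0 °C and low ruthenium loading, well before the benzyl ether is attacked.

Step 2
Reactants: 3 (4S)-4-[2-(benzyloxy)ethyl]-1,3,2-dioxathiolane 2,2-dioxide; 4 dimethyl malonate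
Product: 6 dimethyl (2S)-2-[2-(benzyloxy)ethyl]cyclopropane-1,1-dicarboxylate, via open-chain sulfate monoester 5 (not isolated)
Conditions: NaH (2.2 equiv), DME, 0 °C; add 3, rt to 85 °C
Reagents that add atoms: none
Why: Double malonate alkylation by a 1,2-cyclic sulfate: sodium malonate opens 3 at the primary carbon to give 5, whose second malonate anion displaces the secondary sulfate in a 3-exo-tet SN2 with inversion. The descriptor stays S only because the CIP priorities change. Attack in the opposite order would give the same enantiomer.

Step 3
Reactants: 6 dimethyl (2S)-2-[2-(benzyloxy)ethyl]cyclopropane-1,1-dicarboxylate; 7 pentanal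
Product: 8 dimethyl (2R,5R)-5-[2-(benzyloxy)ethyl]-2-butyloxolane-3,3-dicarboxylate
Conditions: 7 (3 equiv, slow addition), SnCl4 (1.0 equiv), CH2Cl2, −20 °C to rt
Reagents that add atoms: none
Why: SnCl4 chelates the two ester carbonyls of 6 and polarises the bond between the malonate carbon and the donor carbon without breaking it, since a secondary alkyl carbon cannot support a free cation. The carbonyl oxygen of 7 then attacks the donor carbon from the back (SN2-like, inversion), forming O1–C2 of the target and an oxocarbenium ion paired with a tin malonate enolate. Attack of the malonate carbon on the oxocarbenium carbon forms C4–C5 and closes the oxolane; this is formally a 5-endo-trig (enol-exo) aldol-type closure, feasible because the electrophile is a heteroatom-stabilised cation held in an ion pair. The closest known reaction type is the Lewis acid-promoted (3+2) annulation of aldehydes with donor–acceptor cyclopropane-1,1-diesters, established for aryl, vinyl and (with stronger Lewis acids) alkyl donors and for aromatic, conjugated and aliphatic aldehydes; the alkyl-donor/aliphatic-aldehyde pairing used here is the least explored. The stereocentre at the former donor carbon (C5 of 8, C2 of the target) is fixed by stereospecific inversion of the S centre of 6, so enantiopurity is inherited from 1. The butyl-bearing centre (C2 of 8, C5 of the target) is set in the ring closure: the (E)-oxocarbenium ion reacts through an envelope with butyl and the benzyloxyethyl group both pseudoequatorial, which places them cis. The step needs cis diastereoselectivity and complete stereochemical transfer; the first rests on this envelope preference, the second on the absence of any cation-stabilising group at the donor carbon. Excess aldehyde added slowly to the cold mixture is meant to outrun Lewis acid-promoted aldol and trimerisation of 7.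

Step 4
Reactants: 8 dimethyl (2R,5R)-5-[2-(benzyloxy)ethyl]-2-butyloxolane-3,3-dicarboxylate
Product: 9 (2R,5R)-5-[2-(benzyloxy)ethyl]-2-butyloxolane-3,3-dicarboxylic acid
Conditions: KOH (excess), MeOH/H2O, reflux; cold aq. HCl to pH 2
Reagents that add atoms: potassium hydroxide, [K+].[OH-]
Why: Saponification of both esters by acyl–oxygen cleavage. The malonate carbon is quaternary, so no enolate can form and the ring oxygen cannot be expelled; both stereocentres are untouched. Cold acidification avoids premature decarboxylation, which would in any case lie on the path.

Step 5
Reactants: 9 (2R,5R)-5-[2-(benzyloxy)ethyl]-2-butyloxolane-3,3-dicarboxylic acid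
Product: 11 (2R,5R)-2-[2-(benzyloxy)ethyl]-5-butyloxolane, via monocarboxylic acid 10 (not isolated)
Conditions: 9-mesityl-10-phenylacridinium tetrafluoroborate (5 mol%), PhSSPh (10 mol%), i-Pr2NEt (20 mol%), CF3CH2OH, 450 nm LEDs, rt
Reagents that add atoms: none
Why: Photoredox hydrodecarboxylation, a reaction type documented for the double decarboxylation of dialkylmalonic acids. The excited acridinium oxidises the carboxylate, CO2 is lost, and thiophenol formed from the disulfide returns a hydrogen atom; a second cycle on 10 removes the remaining carboxyl. Both radicals sit on the carbon that becomes the C4 methylene, so no stereocentre is at stake.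

Step 6
Reactants: 11 (2R,5R)-2-[2-(benzyloxy)ethyl]-5-butyloxolane
Product: 12 2-[(2R,5R)-5-butyloxolan-2-yl]ethan-1-ol
Conditions: H2 (1 atm), 10% Pd/C, EtOH, rt
Reagents that add atoms: none
Why: Catalytic hydrogenolysis cleaves only the benzylic C–O bond; the secondary dialkyl ether bonds of the ring are inert under these conditions.

Step 7
Reactants: 12 2-[(2R,5R)-5-butyloxolan-2-yl]ethan-1-ol
Product: 13 2-[(2R,5R)-5-butyloxolan-2-yl]acetaldehyde
Conditions: TEMPO (2,2,6,6-tetramethylpiperidin-1-oxyl, 10 mol%), PhI(OAc)2 (1.1 equiv), CH2Cl2, rt
Reagents that add atoms: none
Why: Oxoammonium-mediated oxidation of a primary alcohol stops at the aldehyde and runs without base, so the β-alkoxy aldehyde is not enolised and the ring oxygen is not eliminated. Aldehyde 13 is used directly in the next step.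

Step 8
Reactants: 13 2-[(2R,5R)-5-butyloxolan-2-yl]acetaldehyde; 14 1-bromotetradecane
Product: 16 1-[(2R,5R)-5-butyloxolan-2-yl]hexadecan-2-ol (both epimers at the carbinol carbon), via tetradecylmagnesium bromide 15 (not isolated)
Conditions: Mg, THF, reflux (14 to 15); then 13, THF, −78 to 0 °C; aq. NH4Cl
Reagents that add atoms: none
Why: Grignard addition to an aldehyde; at low temperature 1,2-addition of a primary alkylmagnesium halide outpaces enolisation. The new carbinol centre forms without control, which is harmless because it is oxidised in step 9.

Step 9
Reactants: 16 1-[(2R,5R)-5-butyloxolan-2-yl]hexadecan-2-ol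
Product: 17 1-[(2R,5R)-5-butyloxolan-2-yl]hexadecan-2-one
Conditions: Dess–Martin periodinane (1.3 equiv), CH2Cl2, rt
Reagents that add atoms: none
Why: Dess–Martin oxidation converts both epimers of 16 into the same ketone under non-basic conditions, so the β-alkoxy ketone does not undergo retro-oxa-Michael opening and the cis ring configuration is kept.

## Compound list

1 | (2S)-4-(benzyloxy)butane-1,2-diol | OC[C@@H](O)CCOCc1ccccc1 | starting material
2 | (4S)-4-[2-(benzyloxy)ethyl]-1,3,2-dioxathiolane 2-oxide (both sulfur epimers) | O=S1OC[C@@H](O1)CCOCc2ccccc2 | intermediate (not isolated)
3 | (4S)-4-[2-(benzyloxy)ethyl]-1,3,2-dioxathiolane 2,2-dioxide | O=S1(=O)OC[C@@H](O1)CCOCc2ccccc2 | intermediate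
4 | dimethyl malonate | COC(=O)CC(=O)OC | starting material
5 | sodium (2R)-4-(benzyloxy)-1-(1,3-dimethoxy-1,3-dioxopropan-2-yl)butan-2-yl sulfate | COC(=O)C(C(=O)OC)C[C@@H](OS(=O)(=O)[O-])CCOCc1ccccc1.[Na+] | intermediate (not isolated)
6 | dimethyl (2S)-2-[2-(benzyloxy)ethyl]cyclopropane-1,1-dicarboxylate | COC(=O)C1(C(=O)OC)C[C@H]1CCOCc2ccccc2 | intermediate
7 | pentanal | CCCCC=O | starting material
8 | dimethyl (2R,5R)-5-[2-(benzyloxy)ethyl]-2-butyloxolane-3,3-dicarboxylate | c1ccccc1COCC[C@H]1CC(C(=O)OC)(C(=O)OC)[C@@H](CCCC)O1 | intermediate
9 | (2R,5R)-5-[2-(benzyloxy)ethyl]-2-butyloxolane-3,3-dicarboxylic acid | c1ccccc1COCC[C@H]1CC(C(=O)O)(C(=O)O)[C@@H](CCCC)O1 | intermediate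
10 | (2R,5R)-5-[2-(benzyloxy)ethyl]-2-butyloxolane-3-carboxylic acid (both C3 epimers) | c1ccccc1COCC[C@H]1CC(C(=O)O)[C@@H](CCCC)O1 | intermediate (not isolated)
11 | (2R,5R)-2-[2-(benzyloxy)ethyl]-5-butyloxolane | c1ccccc1COCC[C@H]1CC[C@@H](CCCC)O1 | intermediate
12 | 2-[(2R,5R)-5-butyloxolan-2-yl]ethan-1-ol | OCC[C@H]1CC[C@@H](CCCC)O1 | intermediate
13 | 2-[(2R,5R)-5-butyloxolan-2-yl]acetaldehyde | O=CC[C@H]1CC[C@@H](CCCC)O1 | intermediate
14 | 1-bromotetradecane | CCCCCCCCCCCCCCBr | starting material
15 | tetradecylmagnesium bromide | CCCCCCCCCCCCCC[Mg]Br | intermediate (not isolated)
16 | 1-[(2R,5R)-5-butyloxolan-2-yl]hexadecan-2-ol (both carbinol epimers) | CCCCCCCCCCCCCCC(O)C[C@H]1CC[C@@H](CCCC)O1 | intermediate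
17 | 1-[(2R,5R)-5-butyloxolan-2-yl]hexadecan-2-one | CCCCCCCCCCCCCCC(=O)C[C@H]1CC[C@@H](CCCC)O1 | target

## Step count and least certain steps

Total: 9 steps. Longest linear sequence: 9 steps, from 1 to 17; compounds 4, 7 and 14 enter as purchased reagents.

**Step 3 (key step).** Ring opening of a cyclopropane whose donor carbon is a plain secondary alkyl carbon is slow. Meanwhile the tin Lewis acid promotes aldol self-condensation and cyclotrimerisation of the enolisable aldehyde and chloride transfer to the activated cyclopropane, so the productive pathway may be outrun. The cis preference may also erode, because a primary alkyl group on the oxocarbenium carbon distinguishes the two envelopes less than an aryl group does.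

Fallback, setting out from 3 and returning at 11: the ring is built by alkylation and hydroalkoxylation, and the second stereocentre is set by hydrogenation.
- Hex-1-yne is deprotonated with n-BuLi to lithium hex-1-yn-1-ide F1, which opens 3 at the primary carbon (THF, −78 °C to rt).
- Hydrolysis of the resulting sulfate monoester (cat. H2SO4, wet THF) should give (3R)-1-(benzyloxy)dec-5-yn-3-ol F2 with the carbinol configuration of 1 untouched.
- Gold-catalysed 5-endo-dig cycloisomerisation (AuCl(PPh3)/AgOTf, toluene, rt) should give (2R)-2-[2-(benzyloxy)ethyl]-5-butyl-2,3-dihydrofuran F3.
- Hydrogenation of this cyclic enol ether over Rh/Al2O3 (H2, EtOAc, trace Et3N), from the face remote from the C2 substituent, should give 11.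

This road is shorter, but its cis selectivity is only a steric preference in a heterogeneous hydrogenation, which is why it is held in reserve.

**Step 5.** The second decarboxylation may stall at the monoacid stage, or the strongly oxidising excited acridinium may attack the benzyl ether in competition with the carboxylate.

Fallback, setting out from 9 and returning at 11:
- Diacid 9 is decarboxylated thermally (DMSO, about 120 °C) to 10, which is isolated.
- Acid 10 is coupled with N-hydroxypyridine-2-thione (DCC, cat. DMAP, CH2Cl2, dark) to the Barton ester 2-sulfanylidenepyridin-1(2H)-yl (2R,5R)-5-[2-(benzyloxy)ethyl]-2-butyloxolane-3-carboxylate F4.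
- Barton reductive decarboxylation of F4 (t-BuSH, visible light, toluene) should give 11.

**Step 4.** Hydrolysis may stop at the half-ester, because the second ester sits on a quaternary carbon flanked by the butyl-bearing ring carbon.

Fallback, setting out from 8 and returning at 10:
- Krapcho demethoxycarbonylation (LiCl, wet DMSO, 150 °C) removes one ester to give methyl (2R,5R)-5-[2-(benzyloxy)ethyl]-2-butyloxolane-3-carboxylate F5. The transient ester enolate is β to the ring oxygen, but expelling it would be a 5-endo elimination and is expected to lose to protonation.
- The unhindered ester of F5 is saponified (LiOH, THF/H2O, rt) to 10.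
- Acid 10 is then carried to 11 by a single cycle of the step 5 conditions.

**Step 8.** The basic Grignard reagent may enolise the β-alkoxy aldehyde instead of adding to it. This would return starting aldehyde and aldol products and could trigger elimination of the ring oxygen, which would scramble C2.

Fallback, setting out from 12 and returning at 17:
- Alcohol 12 is oxidised (TEMPO, PhI(OAc)2, MeCN/H2O) to 2-[(2R,5R)-5-butyloxolan-2-yl]acetic acid F6.
- F6 is coupled with N,O-dimethylhydroxylamine hydrochloride (carbonyldiimidazole, CH2Cl2) to 2-[(2R,5R)-5-butyloxolan-2-yl]-N-methoxy-N-methylacetamide F7.
- Addition of 15 to F7 (THF, 0 °C) should give 17 directly through the stable magnesium chelate, with no aldehyde and no final oxidation.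

## Further compounds

F1 | step 3 | lithium hex-1-yn-1-ide | [Li]C#CCCCC
F2 | step 3 | (3R)-1-(benzyloxy)dec-5-yn-3-ol | CCCCC#CC[C@@H](O)CCOCc1ccccc1
F3 | step 3 | (2R)-2-[2-(benzyloxy)ethyl]-5-butyl-2,3-dihydrofuran | CCCCC1=CC[C@@H](O1)CCOCc2ccccc2
F4 | step 5 | 2-sulfanylidenepyridin-1(2H)-yl (2R,5R)-5-[2-(benzyloxy)ethyl]-2-butyloxolane-3-carboxylate (both C3 epimers) | c1ccccc1COCC[C@H]1CC(C(=O)On2ccccc2=S)[C@@H](CCCC)O1
F5 | step 4 | methyl (2R,5R)-5-[2-(benzyloxy)ethyl]-2-butyloxolane-3-carboxylate (both C3 epimers) | c1ccccc1COCC[C@H]1CC(C(=O)OC)[C@@H](CCCC)O1
F6 | step 8 | 2-[(2R,5R)-5-butyloxolan-2-yl]acetic acid | OC(=O)C[C@H]1CC[C@@H](CCCC)O1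
F7 | step 8 | 2-[(2R,5R)-5-butyloxolan-2-yl]-N-methoxy-N-methylacetamide | CON(C)C(=O)C[C@H]1CC[C@@H](CCCC)O1
A1 | alternative 1 | furan | c1ccoc1
A2 | alternative 1 | 1,1,3,3-tetrabromopropan-2-one | BrC(Br)C(=O)C(Br)Br
A3 | alternative 1 | meso-8-oxabicyclo[3.2.1]oct-6-en-3-one | O=C1C[C@H]2C=C[C@@H](C1)O2
A4 | alternative 2 | hexa-1,5-diene | C=CCCC=C
A5 | alternative 2 | [(2R,5S)-oxolane-2,5-diyl]dimethanol (meso, cis) | OC[C@H]1CC[C@@H](CO)O1
A6 | alternative 2 | [(2R,5S)-5-(hydroxymethyl)oxolan-2-yl]methyl acetate | CC(=O)OC[C@H]1CC[C@@H](CO)O1
A7 | alternative 3 | ethyl (2E)-3-{[(3R)-1-iodoheptan-3-yl]oxy}prop-2-enoate | ICC[C@@H](CCCC)O/C=C/C(=O)OCC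
A8 | alternative 3 | ethyl 2-[(2R,5R)-5-butyloxolan-2-yl]acetate | CCOC(=O)C[C@H]1CC[C@@H](CCCC)O1
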